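Which of these recipes should we run next to end with the most target, and what do we have to reckon to choose?

| setting | teal | amber | green | grey | violet |
|---|---|---|---|---|---|
| substrate | 0.50 M | 0.50 M | 0.50 M | 0.50 M (fed, over 12 d) | 0.50 M |
| first nucleophile | 1.00 M | 1.00 M | 1.00 M | 1.00 M | 1.00 M |
| second nucleophile | 0.500 M (in portions, 2, over 12 d) | 0.500 M (fed, over 12 d) | 0.500 M | 0.500 M | 0.500 M (fed, over 12 d) |
| temperature | 35 °C | 35 °C |  | 35 °C |  |
| time | 20 d | 20 d | 20 d | 20 d | 20 d |
| remark | first portion at the start, last at 12 d | all else is in the flask from the start; the feed brings no volume worth counting | everything together at the start at −5 °C, warmed to 35 °C at 12 d | all else is in the flask from the start; the feed brings no volume worth counting | the addition at −5 °C, then warmed to 35 °C; the feed brings no volume worth counting |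

    substrate → intermediate (k1 = 0.63 h⁻¹, Ea1 = 106 kJ mol⁻¹)
    first nucleophile + intermediate → target (k2 = 18 L mol⁻¹ h⁻¹, Ea2 = 47.0 kJ mol⁻¹)
    second nucleophile + intermediate → other capture product (k3 = 7.1 L mol⁻¹ h⁻¹, Ea3 = 74.0 kJ mol⁻¹)
    2 second nucleophile → self-condensation product (k4 = 0.0053 L mol⁻¹ h⁻¹, Ea4 = 82.0 kJ mol⁻¹)
    second nucleophile + target → over-reaction product (k5 = 0.0056 L mol⁻¹ h⁻¹, Ea5 = 79.0 kJ mol⁻¹)
    (constants at 35 °C)

- the flask that comes out highest in amount of target, in percent of the substrate charged, or "all alike" when all lie within 1.5 percentage points (teal / amber / green / grey / violet / all alike)
- target at the end, in percent of the substrate charged, teal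
- target at the end, in percent of the substrate charged, amber
- target at the end, in percent of the substrate charged, green
- target at the end, in percent of the substrate charged, grey
- target at the end, in percent of the substrate charged, violet

- where a step has two of a species, its rate is k times that concentration squared, and two are used at each turn
- the list of constants is for 35 °C, to be carried to other temperatures by the activation energies

Substrate lives about 1.59 h at 35 °C, far shorter than the dosing time of 12 d, so in a warm flask target appears soon after substrate enters, and we follow what happens to target afterwards. Target standing in second nucleophile at concentration c decays pseudo-first-order with constant kO·c, where kO is the over-reaction constant. We therefore carry the wear time, the lifetime of target in the whole charge a of second nucleophile, L = 1/(kO·a) = 14.9 d, and replace the falling curve by its mean c̄ over the time t that target stands, which gives the surviving fraction S = exp(−(c̄/a)·t/L). Since L is shorter than the run, this loss matters, but self-condensation alone halves the charge in 7.86 d, sooner than L, so the curve must not be taken as flat. With kS the self-condensation constant and b the starting concentration, that step alone gives c̄·t = ln(1 + 2·kS·b·t)/(2·kS), and we knowingly ignore what the other steps consume.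

In teal, target forms at the start and sees the first portion, 0.250 M, then a refreshed 0.392 M after the last portion. So c̄ is 0.227 M and S is 54.4 %. In grey, the average target is born at mid-feed and stands 14.0 d in a curve already fallen, so c̄ is 0.196 M and S is 69.2 %, higher than in teal.

Capture selectivity, the first nucleophile's share of the two capture rates, is 91.0 % in teal with the first portion in the flask. In grey, taken at the feed-time mean 0.304 M, it is 89.3 %. Our reckoning ends at 49.5 % target for teal and 61.8 % for grey, so we would charge grey before teal; amber and the cold flasks we leave unreckoned.

The forecast, higher than our reckoning for teal and for grey, named grey, with 58.7 % for teal, 61.9 % for amber, 64.2 % for green, 67.8 % for grey and 64.4 % for violet, on the ground that “The real loss is target destroyed by leftover second nucleophile”. The simulation gives grey as highest, with 58.7 % for teal, 62.1 % for amber, 64.3 % for green, 68.3 % for grey and 64.5 % for violet.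

In grey, target over target plus over-reaction product reads 77.1 % against our 69.2 %, and the mean second nucleophile over the first 12 d, 0.267 M, lies below our 0.304 M, so our curve stood too high. Without self-condensation, grey's lead over teal of 9.6 percentage points becomes −4.9 points. For teal's neighbour with 2.0 M of second nucleophile, L and the same curve give S = 24.5 %. That flask holds 20.8 % target beside 48.8 % over-reaction product, a surviving fraction of 29.9 %.

The constants used here are invented; what happens was integrated by code.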